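The earlier runs and the new flask were generated by integration with made-up constants; noise was put on by code.

At early times the first end groups fell faster in cedar than in ash, 77% left against 90% at 0.125 d, so I took the rate as k[first end groups][second end groups].

| setting | ash | cedar | flask |
|---|---|---|---|
| first end groups | 0.050 M | 0.050 M | 0.050 M |
| second end groups | 0.034 M | 0.075 M | 0.0500 M |
| remark | run made earlier | run made earlier |  |
| time |  |  | 4.0 d |

| run | time / d | first end groups / % | links / % |
|---|---|---|---|
| ash | 0.125 | 90 | 11 |
| ash | 0.333 | 76 | 23 |
| ash | 0.625 | 62 | 36 |
| ash | 1.04 | 54 | 46 |
| ash | 1.67 | 46 | 51 |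
| ash | 2.08 | 43 | 54 |
| ash | 2.50 | 41 | 56 |
| cedar | 0.125 | 77 | 20 |
| cedar | 0.333 | 55 | 46 |
| cedar | 0.625 | 38 | 60 |
| cedar | 1.04 | 24 | 77 |
| cedar | 1.67 | 15 | 89 |
| cedar | 2.08 | 9 | 90 |
| cedar | 2.50 | 3 | 94 |

(readings scatter by 1.5 percentage points)

* why nothing more happens at 4.0 d, or that something still does (forward and back rates have come level / all of the first end groups has reacted / the second end groups has run out first / it is still moving)
* share of the first end groups used up at 4.0 d
* links at 4.0 d, in percent of the first end groups charged

Each link uses one of each end group, so in cedar [second end groups] stayed above [first end groups] by the difference of the charges. That balance, integrated with the 24% left at 1.04 d, gave the reading k, the second-order rate constant, 3.21 × 10⁻⁴ M⁻¹ s⁻¹.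

But the flask has equal charges, so its two concentrations stay equal, and by the forward step its share left is 1/(1 + k[first end groups]₀t). I reckoned 15.3% left at 4.0 d, so 84.7% used up by the forward step, an estimate that carries the scatter of the one reading behind k and counts no way back. The same formula gave 26.5% left at half the time, a fall of 11 percentage points in the second half, more than the stopping limit, so I expected it still to be moving.

The forecast gave 83% used up (79% to 86%), 82% links (78% to 86%) and the verdict "far above the 0.6-point criterion, so the reaction is still moving".

The flask gave 82.6% used up and 82.6% links at 4.0 d, and the verdict was it is still moving.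

    first end groups + second end groups ⇌ links + by-product (K = 44.1, k = 3.43 × 10⁻⁴ M⁻¹ s⁻¹)

The forward half-life of first end groups in the flask was 0.80 d at 0.477 d, short against 4.0 d. By 4.00 d it had stretched to 2.7 d, and my k with the 17% left gives 2.87 d. A neighbour flask with 0.020 M of second end groups made those the limiting reagent; the same balance and k gave 2.19% of them left by the forward step, and at 4.00 d it held 2.93%, with 38.8% of its first end groups used up.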